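The numbers are assumed; the result is computed.

I read this flask at 15 d, and what I carry to that reading is one share: how much of the charge slips away through the other conformer.

    starting material ⇌ other conformer (K1 = 0.018, k1 = 0.10 /h)
    starting material → target (k2 = 0.081 /h)
    other conformer → isomer of the product A (k3 = 0.096 /h)
    other conformer ⇌ third conformer (K4 = 1.2, k4 = 0.062 /h)
    third conformer → third product (k5 = 0.078 /h)
    target ⇌ isomer of the product B (K6 = 0.73, k6 = 0.059 /h)
    solid substrate ⇌ starting material, rate k7*(cs7 - [starting material]) while solid is left; crystals form when [starting material] > cs7 (cs7 = 15 mM, k7 = 1.8 /h)

solid substrate 16 mM; time 15 d

- solid substrate is a solid; its amount is given per volume of the solution
- at the start none of the solid substrate is in solution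
- in a conversion other conformer counts as not yet reacted; third conformer counts as reacted
- what has only dissolved of solid substrate counts as not reacted
- the reaction counts as stopped when no species that holds the solid substrate changes by six tenths of a point or more over the second half of the time
- run time (flask): 15 d

1. why nothing more happens at 15 d, or that something still does (for what has run out or reacted, a solid counts together with what of it has only dissolved; other conformer counts as not reacted) (forward and back rates have come level / all of the solid substrate has reacted / it is still moving)
2. part of the solid substrate that has turned into other species by 15 d (what has only dissolved and other conformer do not count)
3. the target standing at 15 d, as a percentage of the solid substrate charged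
4. the isomer of the product B standing at 15 d, as a percentage of the solid substrate charged

The half-life of the starting material on its way to the target, 0.36 d, fits 41.7 times into 15 d, and the forward half-life of the target, 0.49 d, is shorter than that time. So I expect the solid to be used up and c(isomer of the product B) to stand at 0.73 times c(target). No leak puts the target at 57.8%, my bound from above.

For the bound from below I hold c(other conformer) at 0.018 times c(starting material), a fast pre-equilibrium, since its relaxation half-life of 0.123 h is far shorter than 0.36 d. I also count whatever enters the third conformer as lost. Then 3.39% leaks and the target stands at 55.8%.

Now I go round. The third conformer also returns, and 60.2% of what enters it goes on to the third product, so the drain on the other conformer is 0.133 /h and the leak falls to 2.88%. Going round once more, that drain holds c(other conformer) slightly below balance, at 0.0176 times c(starting material). This gives 2.81%, the leak share: the part of the charge that ends as isomer of the product A or third product. Past the dissolving, rates are first order, so the charge drops out of this share. I commit to target 56.2% and isomer of the product B 41.0%.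

The forecast says all of the solid substrate has reacted, conversion 100%, target 56.2% and isomer of the product B 41%, on the ground that “only about 3% leaks to the side products”. Its target lies inside my bracket. The simulation gives all of the solid substrate has reacted, conversion 100%, target 56.2% and isomer of the product B 41.0%.

In this flask the dissolving had 100% of its turnover behind it by 3.00 d and half the conversion was reached at 0.376 d; at 1.50 d starting material was down to 5.43% and isomer of the product B stood at 35.9%. At 7.50 d this flask reads target 56.2% and isomer of the product B 41.0%, with starting material at 0%, and it reads the same at 15.0 d. At 15.0 d in this flask isomer of the product A and third product add up to 2.81%, against the leak share of 2.81%. The neighbour charged with 6.4 mM holds target 56.2%, and at 15.0 d its isomer of the product A and third product add up to 2.81%.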